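**Retrosynthetic overview**

1. The target comes from its hexaacetate by one mild global deacetylation (last step).
2. The cyclohexene, the only ring formed, comes from an endo-selective, chiral-borate-promoted Diels–Alder reaction of a 2'-hydroxychalcone with a dienyl chalcone. This makes both ring bonds and all three stereocentres at once.
3. Each enone C(=O)–Cα bond is made by using a salicylaldehyde formyl carbon as an acyl anion equivalent (chelated acyl–rhodium hydride) and adding it to the terminal carbon of an arylalkyne. The conditions are neutral, so acetates survive and no aldol or protecting-group exchange is needed.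
4. Both salicylaldehydes come from one 3-iodo-2,4-dihydroxybenzaldehyde by Suzuki coupling. The alkynes come from 4-bromoresorcinol (Negishi ethynylation) and from commercial 4-ethynylphenol.

Assumption: boronates 4 and 11 and alkyne 13 are taken as purchasable, and VANOL (3,3'-diphenyl-2,2'-bi-1-naphthol) is defined as the antipode that gives the (1S,5S,6R) series.

**Route**

Step 1
Reactants: 1 2-iodoresorcinol
Product: 3 2,4-dihydroxy-3-iodobenzaldehyde, via aryl iminium chloride 2 (not isolated)
Conditions: POCl3, DMF, MeCN, 0 °C to rt; then H2O, 50 °C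
Reagents that add atoms: N,N-dimethylformamide CN(C)C=O; water O
Why: Vilsmeier–Haack formylation can only occur at the position para to one hydroxyl and ortho to the other (both such positions are equivalent), so the iodine ends up between the two hydroxyls with no regioisomer.

Step 2
Reactants: 3 2,4-dihydroxy-3-iodobenzaldehyde; 4 (E)-3-methylbut-1-enylboronic acid pinacol ester
Product: 5 2,4-dihydroxy-3-[(E)-3-methylbut-1-en-1-yl]benzaldehyde
Conditions: Pd(OAc)2 (5 mol %), SPhos (10 mol %), K3PO4, dioxane/H2O 4:1, 80 °C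
Reagents that add atoms: none
Why: Suzuki–Miyaura coupling of the aryl iodide proceeds with retention of the (E)-alkenyl geometry, and the bulky electron-rich phosphine copes with the doubly ortho-substituted, phenoxide-rich ring.

Step 3
Reactants: 5 2,4-dihydroxy-3-[(E)-3-methylbut-1-en-1-yl]benzaldehyde
Product: 6 4-formyl-3-hydroxy-2-[(E)-3-methylbut-1-en-1-yl]phenyl acetate
Conditions: Ac2O (1.05 equiv), pyridine, CH2Cl2, −10 °C
Reagents that add atoms: acetic anhydride CC(=O)OC(C)=O
Why: Selective O-acylation, because the hydroxyl ortho to the formyl group is tied up in an intramolecular hydrogen bond and only the para hydroxyl reacts with one equivalent of anhydride.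

Step 4
Reactants: 7 4-bromoresorcinol
Product: 8 4-bromo-1,3-phenylene diacetate
Conditions: Ac2O, pyridine, DMAP (cat.), CH2Cl2, rt
Reagents that add atoms: acetic anhydride CC(=O)OC(C)=O
Why: Exhaustive O-acylation of both phenols gives a base-free-stable aryl bromide whose protecting groups match those of the rest of the route.

Step 5
Reactants: 8 4-bromo-1,3-phenylene diacetate
Product: 9 4-ethynyl-1,3-phenylene diacetate
Conditions: HC≡CMgBr, ZnBr2, THF, 0 °C; then 8, Pd(PPh3)4 (5 mol %), THF, 50 °C
Reagents that add atoms: ethynylmagnesium bromide C#C[Mg]Br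
Why: Negishi coupling of ethynylzinc bromide (used in excess to suppress double arylation) gives the terminal arylalkyne directly, and the organozinc tolerates the two aryl acetates.

Step 6 (key step)
Reactants: 6 4-formyl-3-hydroxy-2-[(E)-3-methylbut-1-en-1-yl]phenyl acetate; 9 4-ethynyl-1,3-phenylene diacetate
Product: 10 4-{(E)-3-[2,4-bis(acetyloxy)phenyl]prop-2-enoyl}-3-hydroxy-2-[(E)-3-methylbut-1-en-1-yl]phenyl acetate (2'-hydroxychalcone, both alkenes E)
Conditions: [Rh(cod)Cl]2 (2.5 mol %), 1,1'-bis(diphenylphosphino)ferrocene (5 mol %), Na2CO3 (10 mol %), toluene, 80 °C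
Reagents that add atoms: none
Why: Chelation-assisted alkyne hydroacylation, in which the formyl C–H adds oxidatively to monovalent rhodium (held by the ortho phenoxide against decarbonylation) to give an acyl–rhodium hydride that acts as an acyl anion equivalent, syn hydrometalation puts rhodium on the unhindered terminal alkyne carbon, and reductive elimination gives the linear (E)-enone, so a formyl carbon and an alkyne carbon, neither a donor in normal polarity, are joined under neutral conditions that leave three acetates intact.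

Step 7
Reactants: 3 2,4-dihydroxy-3-iodobenzaldehyde; 11 (E)-3-methylbuta-1,3-dienylboronic acid pinacol ester
Product: 12 2,4-dihydroxy-3-[(E)-3-methylbuta-1,3-dien-1-yl]benzaldehyde
Conditions: Pd(OAc)2 (5 mol %), SPhos (10 mol %), K3PO4, dioxane/H2O 4:1, 60 °C
Reagents that add atoms: none
Why: The same Suzuki–Miyaura coupling installs the (E)-dienyl unit with retention of geometry, at a lower temperature to spare the diene.

Step 8
Reactants: 12 2,4-dihydroxy-3-[(E)-3-methylbuta-1,3-dien-1-yl]benzaldehyde; 13 4-ethynylphenol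
Product: 14 (E)-1-{2,4-dihydroxy-3-[(E)-3-methylbuta-1,3-dien-1-yl]phenyl}-3-(4-hydroxyphenyl)prop-2-en-1-one
Conditions: [Rh(cod)Cl]2 (2.5 mol %), 1,1'-bis(diphenylphosphino)ferrocene (5 mol %), Na2CO3 (10 mol %), dioxane, 60 °C, 13 (2 equiv)
Reagents that add atoms: none
Why: The same chelation-assisted hydroacylation (acyl–rhodium hydride as acyl anion equivalent) gives the linear (E)-enone, and the terminal alkyne is expected to insert much faster than the hindered, doubly ortho-flanked 1,3-diene.

Step 9
Reactants: 14 (E)-1-{2,4-dihydroxy-3-[(E)-3-methylbuta-1,3-dien-1-yl]phenyl}-3-(4-hydroxyphenyl)prop-2-en-1-one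
Product: 15 4-{(E)-3-[4-(acetyloxy)phenyl]prop-2-enoyl}-2-[(E)-3-methylbuta-1,3-dien-1-yl]-1,3-phenylene diacetate
Conditions: Ac2O, pyridine, DMAP (cat.), CH2Cl2, 0 °C to rt
Reagents that add atoms: acetic anhydride CC(=O)OC(C)=O
Why: Exhaustive O-acylation (DMAP forces the chelated 2'-hydroxyl) removes the only group through which boron could activate this enone, so the compound can act only as the diene in the next step.

Step 10
Reactants: 10 the 2'-hydroxychalcone triacetate from step 6; 15 the dienyl chalcone triacetate from step 9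
Product: 16 4-{(E)-3-[4-(acetyloxy)phenyl]prop-2-enoyl}-2-[(1S,5S,6R)-6-{4-(acetyloxy)-2-hydroxy-3-[(E)-3-methylbut-1-en-1-yl]benzoyl}-5-[2,4-bis(acetyloxy)phenyl]-3-methylcyclohex-2-en-1-yl]-1,3-phenylene diacetate (aroyl cis to the aryl on C1, trans to the aryl on C5)
Conditions: VANOL (1.2 equiv, the enantiomer that gives the (1S,5S,6R) adduct), BH3·THF (1.2 equiv), AcOH (1.2 equiv), THF, rt; then 10; then 15 (2 equiv), rt, 48 h; chromatographic removal of the exo isomer
Reagents that add atoms: none
Why: Diels–Alder cycloaddition of the boron-chelated 2'-hydroxy enone, in which suprafacial addition to the (E)-enone fixes aroyl and aryl trans at C6/C5, the endo transition state places the aroyl group cis to the aryl on C1, and the VANOL borate blocks one enone face to give the (1S,5S,6R) enantiomer.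

Step 11
Reactants: 16 the hexaacetate adduct from step 10
Product: 17 (E)-1-{3-[(1S,5S,6R)-6-{2,4-dihydroxy-3-[(E)-3-methylbut-1-en-1-yl]benzoyl}-5-(2,4-dihydroxyphenyl)-3-methylcyclohex-2-en-1-yl]-2,4-dihydroxyphenyl}-3-(4-hydroxyphenyl)prop-2-en-1-one (CNP0140882.1)
Conditions: K2CO3, degassed MeOH/THF, 0 °C to rt; aq. NH4Cl work-up
Reagents that add atoms: none
Why: Base-catalysed transesterification (methanolysis) of the six aryl acetates is fast at low temperature, where the liberated ortho-phenoxide deactivates the aroyl ketone toward enolisation so that C6 is not epimerised.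

**Compound list**

1 | 2-iodoresorcinol | Oc1cccc(O)c1I | starting material
2 | [(2,4-dihydroxy-3-iodophenyl)methylidene]dimethyliminium chloride | C[N+](C)=Cc1ccc(O)c(I)c1O.[Cl-] | intermediate
3 | 2,4-dihydroxy-3-iodobenzaldehyde | O=Cc1ccc(O)c(I)c1O | intermediate
4 | (E)-3-methylbut-1-enylboronic acid pinacol ester | CC(C)/C=C/B1OC(C)(C)C(C)(C)O1 | starting material
5 | 2,4-dihydroxy-3-[(E)-3-methylbut-1-en-1-yl]benzaldehyde | CC(C)/C=C/c1c(O)ccc(C=O)c1O | intermediate
6 | 4-formyl-3-hydroxy-2-[(E)-3-methylbut-1-en-1-yl]phenyl acetate | CC(C)/C=C/c1c(OC(C)=O)ccc(C=O)c1O | intermediate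
7 | 4-bromoresorcinol | Oc1ccc(Br)c(O)c1 | starting material
8 | 4-bromo-1,3-phenylene diacetate | CC(=O)Oc1ccc(Br)c(OC(C)=O)c1 | intermediate
9 | 4-ethynyl-1,3-phenylene diacetate | CC(=O)Oc1ccc(C#C)c(OC(C)=O)c1 | intermediate
10 | 4-{(E)-3-[2,4-bis(acetyloxy)phenyl]prop-2-enoyl}-3-hydroxy-2-[(E)-3-methylbut-1-en-1-yl]phenyl acetate | CC(C)/C=C/c1c(OC(C)=O)ccc(C(=O)/C=C/c2ccc(OC(C)=O)cc2OC(C)=O)c1O | intermediate
11 | (E)-3-methylbuta-1,3-dienylboronic acid pinacol ester | CC(=C)/C=C/B1OC(C)(C)C(C)(C)O1 | starting material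
12 | 2,4-dihydroxy-3-[(E)-3-methylbuta-1,3-dien-1-yl]benzaldehyde | CC(=C)/C=C/c1c(O)ccc(C=O)c1O | intermediate
13 | 4-ethynylphenol | C#Cc1ccc(O)cc1 | starting material
14 | (E)-1-{2,4-dihydroxy-3-[(E)-3-methylbuta-1,3-dien-1-yl]phenyl}-3-(4-hydroxyphenyl)prop-2-en-1-one | CC(=C)/C=C/c1c(O)ccc(C(=O)/C=C/c2ccc(O)cc2)c1O | intermediate
15 | 4-{(E)-3-[4-(acetyloxy)phenyl]prop-2-enoyl}-2-[(E)-3-methylbuta-1,3-dien-1-yl]-1,3-phenylene diacetate | CC(=C)/C=C/c1c(OC(C)=O)ccc(C(=O)/C=C/c2ccc(OC(C)=O)cc2)c1OC(C)=O | intermediate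
16 | (1S,5S,6R) hexaacetate adduct (full name in step 10) | CC1=C[C@H](c2c(OC(C)=O)ccc(C(=O)/C=C/c3ccc(OC(C)=O)cc3)c2OC(C)=O)[C@H](C(=O)c2ccc(OC(C)=O)c(/C=C/C(C)C)c2O)[C@@H](c2ccc(OC(C)=O)cc2OC(C)=O)C1 | intermediate
17 | (E)-1-{3-[(1S,5S,6R)-6-{2,4-dihydroxy-3-[(E)-3-methylbut-1-en-1-yl]benzoyl}-5-(2,4-dihydroxyphenyl)-3-methylcyclohex-2-en-1-yl]-2,4-dihydroxyphenyl}-3-(4-hydroxyphenyl)prop-2-en-1-one | CC1=C[C@H](c2c(O)ccc(C(=O)/C=C/c3ccc(O)cc3)c2O)[C@H](C(=O)c2ccc(O)c(/C=C/C(C)C)c2O)[C@@H](c2ccc(O)cc2O)C1 | target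

**Totals**

Total steps: 11. Longest linear sequence: 6 (steps 1, 2, 3, 6, 10, 11).

**Steps most likely to fail, each with a fallback**

Step 8. The free 1,3-diene of 12 may itself insert into the acyl–rhodium hydride or bind rhodium, and the free 2'-hydroxychalcone 14 may close to a flavanone on heating. The fallback moves this hydroacylation to the end of the route. Setting out from 12, both phenols are acetylated (Ac2O, pyridine, DMAP) to give the diacetate aldehyde F2. F2 serves as the diene in the cycloaddition with 10 under the step-10 conditions to give the formyl adduct F3. K2CO3 in MeOH then frees the pentahydroxy aldehyde F4. Hydroacylation of 13 with F4 under the step-8 conditions, now with no diene present, gives the target directly, so the route is rejoined at 17.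

Step 6. The alkyne may insert the other way round (giving the branched 2-aryl enone) or conversion may stall. The fallback makes the same bond with normal polarity. Setting out from 9 and 6, the alkyne 9 is hydrozirconated with Cp2Zr(H)Cl, transmetalated with Me2Zn, and added to aldehyde 6 (one extra equivalent for the phenol) to give the secondary allylic alcohol F1. MnO2 in CH2Cl2 oxidises F1 to the enone, and the route is rejoined at 10.

Step 10. The endo:exo ratio may be near 1:1 and the enantioselectivity is uncertain for these exact partners. The fallback gives up asymmetric induction in favour of an endo-selective racemic cycloaddition plus resolution. Setting out from 10 and 15, catalysis by silver nanoparticles on SiO2 (zerovalent silver) in CH2Cl2 at 50 °C gives the endo adduct as a racemate, that is 16 together with the mirror-image adduct F5. Preparative chiral SFC removes F5, and the route is rejoined at 16.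

**Further compounds**

F1 | step 6 | 4-[(E)-3-{4-(acetyloxy)-2-hydroxy-3-[(E)-3-methylbut-1-en-1-yl]phenyl}-3-hydroxyprop-1-en-1-yl]-1,3-phenylene diacetate (racemic carbinol) | CC(C)/C=C/c1c(OC(C)=O)ccc(C(O)/C=C/c2ccc(OC(C)=O)cc2OC(C)=O)c1O
F2 | step 8 | 4-formyl-2-[(E)-3-methylbuta-1,3-dien-1-yl]-1,3-phenylene diacetate | CC(=C)/C=C/c1c(OC(C)=O)ccc(C=O)c1OC(C)=O
F3 | step 8 | 2-[(1S,5S,6R)-6-{4-(acetyloxy)-2-hydroxy-3-[(E)-3-methylbut-1-en-1-yl]benzoyl}-5-[2,4-bis(acetyloxy)phenyl]-3-methylcyclohex-2-en-1-yl]-4-formyl-1,3-phenylene diacetate | CC1=C[C@H](c2c(OC(C)=O)ccc(C=O)c2OC(C)=O)[C@H](C(=O)c2ccc(OC(C)=O)c(/C=C/C(C)C)c2O)[C@@H](c2ccc(OC(C)=O)cc2OC(C)=O)C1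
F4 | step 8 | 3-[(1S,5S,6R)-6-{2,4-dihydroxy-3-[(E)-3-methylbut-1-en-1-yl]benzoyl}-5-(2,4-dihydroxyphenyl)-3-methylcyclohex-2-en-1-yl]-2,4-dihydroxybenzaldehyde | CC1=C[C@H](c2c(O)ccc(C=O)c2O)[C@H](C(=O)c2ccc(O)c(/C=C/C(C)C)c2O)[C@@H](c2ccc(O)cc2O)C1
F5 | step 10 | (1R,5R,6S) enantiomer of hexaacetate adduct 16 | CC1=C[C@@H](c2c(OC(C)=O)ccc(C(=O)/C=C/c3ccc(OC(C)=O)cc3)c2OC(C)=O)[C@@H](C(=O)c2ccc(OC(C)=O)c(/C=C/C(C)C)c2O)[C@H](c2ccc(OC(C)=O)cc2OC(C)=O)C1
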